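**Retrosynthetic overview**
1. The Z alkene (C3=C4) and the free alkyne are made last from a Me3Si-capped 1,3-diyne, so the ring alkene is the only alkene that ever meets Br+.
2. Ring B (tetrahydrofuran, O–C9 and C10–Br) comes from 5-exo bromoetherification of a cis-2,7-disubstituted oxepene by the C6 hydroxyl.
3. Ring A (oxepene carrying exocyclic C13HBr–Et) comes from ring contraction of a trans-2-ethyl-3-bromo-oxocene through a bicyclic oxiranium ion. O moves from C13 to C12 and Br from C12 to C13, each with inversion.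
4. The oxocene comes from ring-closing metathesis (C9=C10), C12 from allylboration, and the C7–O–C13 link from SN2 of the C7 alkoxide on the triflate of methyl (S)-2-hydroxybutanoate.
5. C5–C8 with both carbinol centres come from (2S,3S)-diepoxybutane, opened by vinyl at C8 and by a diynyl anion at C5. Ring order: eight-membered, then seven-membered (ring A), then five-membered (ring B).

Atom labels C1–C15 run along the chain from the alkyne terminus.
Assumption: enantiopure (2S,3S)-diepoxybutane, methyl (S)-2-hydroxybutanoate and buta-1,3-diynyl(trimethyl)silane are taken as catalogue items.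

**Step 1**
Reactants: 1 (2S,3S)-1,2:3,4-diepoxybutane
Product: 2 (S)-1-[(S)-oxiran-2-yl]but-3-en-1-ol
Conditions: vinylMgBr (1.0 equiv), CuI (10 mol %), 1 (2 equiv), THF, −40 °C; H2O quench
Reagents that add atoms: vinylmagnesium bromide C=C[Mg]Br
Why: Copper-catalysed Grignard opening of a terminal epoxide occurs only at the CH2 terminus (C8–C9 bond), so C6 and C7 keep the configuration of 1, the two epoxides of C2-symmetric 1 are equivalent, and the excess of 1 holds back double opening.

**Step 2**
Reactants: 3 methyl (S)-2-hydroxybutanoate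
Product: 4 methyl (S)-2-(trifluoromethylsulfonyloxy)butanoate
Conditions: Tf2O, 2,6-lutidine, CH2Cl2, −78 to 0 °C
Reagents that add atoms: triflic anhydride O=S(=O)(OS(=O)(=O)C(F)(F)F)C(F)(F)F
Why: This is a standard O-triflation of an α-hydroxy ester, and the stereocentre (future C13) is not touched.

**Step 3**
Reactants: 2 (S)-1-[(S)-oxiran-2-yl]but-3-en-1-ol; 4 methyl (S)-2-(trifluoromethylsulfonyloxy)butanoate
Product: 5 methyl (R)-2-{(S)-1-[(S)-oxiran-2-yl]but-3-enyloxy}butanoate
Conditions: NaH, THF, −20 °C; then 4, −20 to 0 °C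
Reagents that add atoms: none
Why: In this Williamson etherification of the muramic-acid type the sodium alkoxide displaces the activated α-triflate by SN2 with inversion, which sets C13 as (R) and makes the C7–O–C13 link, while low temperature in an aprotic solvent holds back Payne migration.

**Step 4**
Reactants: 5 methyl (R)-2-{(S)-1-[(S)-oxiran-2-yl]but-3-enyloxy}butanoate
Product: 6 (R)-2-{(S)-1-[(S)-oxiran-2-yl]but-3-enyloxy}butanal
Conditions: i-Bu2AlH (1.1 equiv), CH2Cl2, −78 °C; H2O work-up; used crude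
Reagents that add atoms: none
Why: Partial ester reduction stops at the tetrahedral aluminate at −78 °C and gives the aldehyde on hydrolysis, the terminal epoxide is inert at this temperature, and using 6 crude avoids epimerisation at C13.

**Step 5**
Reactants: 6 (R)-2-{(S)-1-[(S)-oxiran-2-yl]but-3-enyloxy}butanal
Product: 7 (3R,4R)-3-{(S)-1-[(S)-oxiran-2-yl]but-3-enyloxy}hept-6-en-4-ol
Conditions: (+)-Ipc2BOMe, allylMgBr, Et2O, 0 °C to rt; then 6, −78 °C; NaOH, H2O2, 0 °C
Reagents that add atoms: allylmagnesium bromide C=CC[Mg]Br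
Why: Brown asymmetric allylboration through a closed chair transition state delivers allyl to the Re face and sets C12 as (R) (12,13-syn) under reagent control, with no Lewis acid present that could open the epoxide.

**Step 6**
Reactants: 7 (3R,4R)-3-{(S)-1-[(S)-oxiran-2-yl]but-3-enyloxy}hept-6-en-4-ol
Product: 8 (2R,3R,8S,5Z)-2-ethyl-8-[(S)-oxiran-2-yl]-3,4,7,8-tetrahydro-2H-oxocin-3-ol
Conditions: second-generation Grubbs catalyst (5 mol %), CH2Cl2 (2 mM), 40 °C
Reagents that add atoms: none
Why: In this ring-closing metathesis of the only two alkenes the gauche preference of the vicinal C12/C13 oxygens folds the chain, the eight-membered ring can hold only a Z alkene, and high dilution suppresses dimers.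

**Step 7**
Reactants: 8 (2R,3R,8S,5Z)-2-ethyl-8-[(S)-oxiran-2-yl]-3,4,7,8-tetrahydro-2H-oxocin-3-ol
Product: 10 (2R,3S,8S,5Z)-3-bromo-2-ethyl-8-[(S)-oxiran-2-yl]-3,4,7,8-tetrahydro-2H-oxocine, via oxocenyl triflate 9 (not isolated)
Conditions: Tf2O, 2,6-lutidine, CH2Cl2, −78 °C; then Bu4NBr (3 equiv), −78 to −20 °C
Reagents that add atoms: tetrabutylammonium bromide CCCC[N+](CCCC)(CCCC)CCCC.[Br-]
Why: Sulfonate activation followed by SN2 displacement with soluble bromide inverts C12 to (S) (Br trans to ethyl), as in the closing bromination of lauroxocane syntheses, and excess bromide at low temperature outruns neighbouring-group pathways and leaves the epoxide alone.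

**Step 8**
Reactants: 10 (2R,3S,8S,5Z)-3-bromo-2-ethyl-8-[(S)-oxiran-2-yl]-3,4,7,8-tetrahydro-2H-oxocine; 11 buta-1,3-diyn-1-yl(trimethyl)silane
Product: 13 (S)-1-[(2S,7S,8R,4Z)-7-bromo-8-ethyl-3,6,7,8-tetrahydro-2H-oxocin-2-yl]-6-(trimethylsilyl)hexa-3,5-diyn-1-ol, via lithium diynide 12 (not isolated)
Conditions: 11, n-BuLi, THF, −78 °C; BF3·OEt2; then 10, −78 °C; H2O quench
Reagents that add atoms: none
Why: In this Yamaguchi–Hirao alkynylation the BF3-activated terminal epoxide is opened at C5 by the weakly basic diynide, C6 keeps its (S) configuration, and the secondary bromide is untouched at −78 °C.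

**Step 9**
Reactants: 13 (S)-1-[(2S,7S,8R,4Z)-7-bromo-8-ethyl-3,6,7,8-tetrahydro-2H-oxocin-2-yl]-6-(trimethylsilyl)hexa-3,5-diyn-1-ol
Product: 15 (S)-1-{(2S,7R)-7-[(S)-1-bromopropyl]-2,3,6,7-tetrahydrooxepin-2-yl}-6-(trimethylsilyl)hexa-3,5-diyn-1-ol, via oxiranium tribromozincate 14 (not isolated)
Conditions: ZnBr2 (20 mol %), CH2Cl2–MeNO2 4:1, 40 °C
Reagents that add atoms: none
Why: Proposed new method: ZnBr2 abstracts bromide from C12 in the conformer whose trans-diequatorial C12–Br bond is antiperiplanar to the O–C13 bond, so the ring oxygen closes on C12 with inversion to oxiranium ion 14; ZnBr3− then returns bromide either to C12 (degenerate, regenerates 13) or from the open exocyclic side to C13 with inversion, which contracts the eight-membered ring to the less strained cis-2,7-disubstituted oxepene and sets C12 (R) and C13 (S) stereospecifically; homoallyl (cyclopropylcarbinyl) ion pairs and their capture by the C6 hydroxyl should be reversible under ZnBr2/HBr, so the mixture is expected to drain to 15, whose exocyclic bromide has no π neighbour; the closest known reaction types are zinc-salt-mediated ring-size changes of cyclic ether sulfonates through bicyclic oxonium ions, the aziridinium-mediated 3-halopiperidine/2-(halomethyl)pyrrolidine interconversion, and silver-promoted oxonium formation from bromo ethers.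

**Step 10**
Reactants: 15 (S)-1-{(2S,7R)-7-[(S)-1-bromopropyl]-2,3,6,7-tetrahydrooxepin-2-yl}-6-(trimethylsilyl)hexa-3,5-diyn-1-ol
Product: 16 (6S,7S,9S,10S,12R,13S)-10,13-dibromo-6,9:7,12-diepoxy-1-(trimethylsilyl)pentadeca-1,3-diyne
Conditions: NBS (1.1 equiv), MeCN, 0 °C, dark
Reagents that add atoms: N-bromosuccinimide O=C1CCC(=O)N1Br
Why: In this 5-exo bromoetherification the C6 hydroxyl can reach C9 only on the ring face that carries its own side chain and bromine ends up anti on C10, which sets C9 (S) and C10 (S) and closes ring B, while the silyl diyne is inert to NBS.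

**Step 11**
Reactants: 16 (6S,7S,9S,10S,12R,13S)-10,13-dibromo-6,9:7,12-diepoxy-1-(trimethylsilyl)pentadeca-1,3-diyne
Product: 19 (3Z,6S,7S,9S,10S,12R,13S)-10,13-dibromo-6,9:7,12-diepoxypentadec-3-en-1-yne (target), via alkenylborane 17 (not isolated), via silyl enyne 18 (not isolated)
Conditions: Cy2BH (1.05 equiv), THF, 0 °C; AcOH, 50 °C; then MeOH, K2CO3 (excess), rt
Reagents that add atoms: none
Why: Zweifel-type monohydroboration of a 1-silyl-1,3-diyne adds H–B syn to the alkyl-substituted triple bond (boron on C3), protonolysis with retention gives the Z alkene, and K2CO3/MeOH protodesilylation frees the alkyne without touching the secondary bromides.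

**Compound list**
1 | (2S,3S)-1,2:3,4-diepoxybutane | C1O[C@@H]1[C@@H]1CO1 | starting material
2 | (S)-1-[(S)-oxiran-2-yl]but-3-en-1-ol | C=CC[C@H](O)[C@@H]1CO1 | intermediate
3 | methyl (S)-2-hydroxybutanoate | CC[C@H](O)C(=O)OC | starting material
4 | methyl (S)-2-(trifluoromethylsulfonyloxy)butanoate | CC[C@H](OS(=O)(=O)C(F)(F)F)C(=O)OC | intermediate
5 | methyl (R)-2-{(S)-1-[(S)-oxiran-2-yl]but-3-enyloxy}butanoate | C=CC[C@H](O[C@H](CC)C(=O)OC)[C@@H]1CO1 | intermediate
6 | (R)-2-{(S)-1-[(S)-oxiran-2-yl]but-3-enyloxy}butanal | C=CC[C@H](O[C@H](CC)C=O)[C@@H]1CO1 | intermediate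
7 | (3R,4R)-3-{(S)-1-[(S)-oxiran-2-yl]but-3-enyloxy}hept-6-en-4-ol | C=CC[C@H](O[C@H](CC)[C@H](O)CC=C)[C@@H]1CO1 | intermediate
8 | (2R,3R,8S,5Z)-2-ethyl-8-[(S)-oxiran-2-yl]-3,4,7,8-tetrahydro-2H-oxocin-3-ol | CC[C@H]1O[C@H]([C@@H]2CO2)C/C=C\C[C@H]1O | intermediate
9 | triflate of 8 (not isolated) | CC[C@H]1O[C@H]([C@@H]2CO2)C/C=C\C[C@H]1OS(=O)(=O)C(F)(F)F | intermediate
10 | (2R,3S,8S,5Z)-3-bromo-2-ethyl-8-[(S)-oxiran-2-yl]-3,4,7,8-tetrahydro-2H-oxocine | CC[C@H]1O[C@H]([C@@H]2CO2)C/C=C\C[C@@H]1Br | intermediate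
11 | buta-1,3-diyn-1-yl(trimethyl)silane | C#CC#C[Si](C)(C)C | starting material
12 | lithium 4-(trimethylsilyl)buta-1,3-diyn-1-ide (not isolated) | [Li]C#CC#C[Si](C)(C)C | intermediate
13 | (S)-1-[(2S,7S,8R,4Z)-7-bromo-8-ethyl-3,6,7,8-tetrahydro-2H-oxocin-2-yl]-6-(trimethylsilyl)hexa-3,5-diyn-1-ol | CC[C@H]1O[C@H]([C@@H](O)CC#CC#C[Si](C)(C)C)C/C=C\C[C@@H]1Br | intermediate
14 | bicyclic oxiranium ion (O+ on C7, C12, C13; ethyl and C11 trans on the three-membered ring), tribromozincate salt (not isolated) | CC[C@@H]1[C@H]2C/C=C\C[C@H]([O+]12)[C@@H](O)CC#CC#C[Si](C)(C)C.Br[Zn-](Br)Br | intermediate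
15 | (S)-1-{(2S,7R)-7-[(S)-1-bromopropyl]-2,3,6,7-tetrahydrooxepin-2-yl}-6-(trimethylsilyl)hexa-3,5-diyn-1-ol | CC[C@H](Br)[C@H]1C/C=C\C[C@H](O1)[C@@H](O)CC#CC#C[Si](C)(C)C | intermediate
16 | (6S,7S,9S,10S,12R,13S)-10,13-dibromo-6,9:7,12-diepoxy-1-(trimethylsilyl)pentadeca-1,3-diyne | C[Si](C)(C)C#CC#CC[C@@H]1O[C@H]2C[C@@H]1O[C@@H]([C@@H](Br)CC)C[C@@H]2Br | intermediate
17 | C3-dicyclohexylboryl (Z)-enyne from 16 (not isolated) | C[Si](C)(C)C#C/C(B(C1CCCCC1)C1CCCCC1)=C\C[C@@H]1O[C@H]2C[C@@H]1O[C@@H]([C@@H](Br)CC)C[C@@H]2Br | intermediate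
18 | 1-trimethylsilyl derivative of the target (not isolated) | C[Si](C)(C)C#C/C=C\C[C@@H]1O[C@H]2C[C@@H]1O[C@@H]([C@@H](Br)CC)C[C@@H]2Br | intermediate
19 | (3Z,6S,7S,9S,10S,12R,13S)-10,13-dibromo-6,9:7,12-diepoxypentadec-3-en-1-yne | C#C/C=C\C[C@@H]1O[C@H]2C[C@@H]1O[C@@H]([C@@H](Br)CC)C[C@@H]2Br | target

**Total steps:** 11. **Longest linear sequence:** 10 (steps 1 and 3–11; the same length from 3 through steps 2–11).

**Steps most likely to fail**

Step 9 (the proposed ring contraction). Participation of an ether oxygen through a three-membered ring is weak. Ionisation may therefore not start, or it may run through the homoallyl π system instead.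
The fallback uses only known chemistry, drops the rearrangement, and closes the seven-membered ring directly by metathesis. It sets out from 2 and comes back at 15.
Purchased (S)-2-hydroxypent-4-enoic acid is esterified (MeOH, cat. H2SO4) to methyl (S)-2-hydroxypent-4-enoate F1 and triflated to methyl (S)-2-(trifluoromethylsulfonyloxy)pent-4-enoate F2. The sodium alkoxide of 2 displaces the triflate with inversion to give methyl (R)-2-{(S)-1-[(S)-oxiran-2-yl]but-3-enyloxy}pent-4-enoate F3. Reduction with i-Bu2AlH gives (R)-2-{(S)-1-[(S)-oxiran-2-yl]but-3-enyloxy}pent-4-enal F4, and chelation-controlled addition of EtMgBr gives the syn alcohol (3R,4R)-4-{(S)-1-[(S)-oxiran-2-yl]but-3-enyloxy}hept-6-en-3-ol F5.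
Ring-closing metathesis then gives (R)-1-{(2R,7S)-7-[(S)-oxiran-2-yl]-2,3,6,7-tetrahydrooxepin-2-yl}propan-1-ol F6. Tf2O followed by Bu4NBr, with inversion at C13, gives (2R,7S)-2-[(S)-1-bromopropyl]-7-[(S)-oxiran-2-yl]-2,3,6,7-tetrahydrooxepine F7. Opening of its epoxide with 12 and BF3·OEt2 gives 15.

Step 3 (secondary alkoxide on a secondary α-triflate). Elimination to the crotonate, acyl attack or Payne migration can compete.
The fallback forms the ether under neutral conditions by carbene O–H insertion. It sets out from 2 and comes back at 5.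
Methyl 2-aminobutanoate is diazotised (isoamyl nitrite, cat. AcOH) to methyl 2-diazobutanoate F8. This is inserted into the O–H bond of 2 with Rh2(O2CCPh3)4 at −78 °C, a catalyst that suppresses the 1,2-hydride shift. The product is 5 together with its C13 epimer, which is removed by chromatography.

Step 7 (SN2 at a ring carbinol flanked by the ether carbon). Elimination or transannular participation in the medium ring can lower the yield.
The fallback brominates before the ring exists. It sets out from 7 and comes back at 10.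
The open-chain alcohol 7 is triflated and displaced with Bu4NBr, with inversion, to give (S)-2-{(S)-1-[(3R,4S)-4-bromohept-6-en-3-yloxy]but-3-enyl}oxirane F9. Ring-closing metathesis of this bromo diene gives 10.

**Further compounds**
F1 | step 9 | methyl (S)-2-hydroxypent-4-enoate | C=CC[C@H](O)C(=O)OC
F2 | step 9 | methyl (S)-2-(trifluoromethylsulfonyloxy)pent-4-enoate | C=CC[C@H](OS(=O)(=O)C(F)(F)F)C(=O)OC
F3 | step 9 | methyl (R)-2-{(S)-1-[(S)-oxiran-2-yl]but-3-enyloxy}pent-4-enoate | C=CC[C@H](O[C@H](CC=C)C(=O)OC)[C@@H]1CO1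
F4 | step 9 | (R)-2-{(S)-1-[(S)-oxiran-2-yl]but-3-enyloxy}pent-4-enal | C=CC[C@H](O[C@H](CC=C)C=O)[C@@H]1CO1
F5 | step 9 | (3R,4R)-4-{(S)-1-[(S)-oxiran-2-yl]but-3-enyloxy}hept-6-en-3-ol | C=CC[C@H](O[C@H](CC=C)[C@H](O)CC)[C@@H]1CO1
F6 | step 9 | (R)-1-{(2R,7S)-7-[(S)-oxiran-2-yl]-2,3,6,7-tetrahydrooxepin-2-yl}propan-1-ol | CC[C@@H](O)[C@H]1C/C=C\C[C@H](O1)[C@@H]2CO2
F7 | step 9 | (2R,7S)-2-[(S)-1-bromopropyl]-7-[(S)-oxiran-2-yl]-2,3,6,7-tetrahydrooxepine | CC[C@H](Br)[C@H]1C/C=C\C[C@H](O1)[C@@H]2CO2
F8 | step 3 | methyl 2-diazobutanoate | CCC(=[N+]=[N-])C(=O)OC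
F9 | step 7 | (S)-2-{(S)-1-[(3R,4S)-4-bromohept-6-en-3-yloxy]but-3-enyl}oxirane | C=CC[C@H](O[C@H](CC)[C@@H](Br)CC=C)[C@@H]1CO1
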